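**Strategy.** The dihydrofuran ring is disconnected at the aryl ether bond O1–C7a. This leads back to an open-chain (1S,2S)-1,2-diarylpropan-1-ol whose ring A is a simple 2-allyl-4-alkylphenol with C7a still C–H. The key step exploits that the C6 hydroxyl of ring A is para to C3a and meta to C7a. Two-electron oxidation of the phenol gives a para-quinol in which C7a is the β-carbon of an enone; the C2 hydroxyl adds there, and loss of water rearomatises ring A. One operation thus achieves a dehydrogenative etherification of the C–H bond meta to the phenol. Both stereocentres are set beforehand by dynamic kinetic resolution of an α-aryl ketone.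

Key step: step 4

Remark: ring atoms carry the benzofuran numbering of the target (O1, C2, C3, C3a, C4–C7, C7a) throughout, also in open-chain and dearomatised compounds.

Step 1
Reactants: 1 3,4,5-trimethoxybenzonitrile
Product: 3 1-(3,4,5-trimethoxyphenyl)propan-1-one, via bromomagnesium ketiminate 2 (not isolated)
Conditions: EtMgBr (1.5 equiv), THF, 60 °C; then 2 M aq. HCl, 25 °C
Reagents that add atoms: ethylmagnesium bromide, CC[Mg]Br; water, O
Why: Grignard addition to an aryl nitrile stops at the N-magnesio ketimine, which cannot take up a second equivalent, and aqueous acid hydrolyses it to the ketone (nitrile-to-ketone Grignard synthesis); no stereocentre is formed.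

Step 2
Reactants: 3 1-(3,4,5-trimethoxyphenyl)propan-1-one; 4 2-allyl-4-bromophenol
Product: 5 rac-2-(3-allyl-4-hydroxyphenyl)-1-(3,4,5-trimethoxyphenyl)propan-1-one
Conditions: Pd2(dba)3 (1.5 mol %), XPhos (4 mol %), NaOtBu (2.5 equiv), THF, 65 °C; aq. NH4Cl work-up
Reagents that add atoms: none
Why: Palladium-catalysed α-arylation of a ketone enolate (Buchwald–Hartwig type: oxidative addition of the C–Br bond to zerovalent palladium, enolate transmetalation, reductive elimination), run with extra base so that the phenol travels as its phenoxide; the new α-stereocentre is deliberately formed racemic because it is resolved dynamically in step 3.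

Step 3
Reactants: 5 rac-2-(3-allyl-4-hydroxyphenyl)-1-(3,4,5-trimethoxyphenyl)propan-1-one
Product: 6 2-allyl-4-[(1S,2S)-1-hydroxy-1-(3,4,5-trimethoxyphenyl)propan-2-yl]phenol
Conditions: trans-RuCl2[(R)-xylbinap][(R)-daipen] (0.5 mol %), KOtBu (1.5 equiv), iPrOH, H2 (10 atm), 25 °C; then AcOH (1.5 equiv)
Reagents that add atoms: none
Why: Noyori-type asymmetric hydrogenation with dynamic kinetic resolution: alkoxide epimerises the α-aryl stereocentre through the enolate faster than the bifunctional RuH/NH catalyst reduces the carbonyl, the (R,R)-configured catalyst fixes the carbinol as S (the sense known for aryl alkyl ketones), and hydride delivery to that face is Felkin–Anh (anti to the α-aryl group) only in the (S)-ketone, so the matched enantiomer is funnelled to the (1S,2S) alcohol; the outer-sphere mechanism leaves the allyl C=C untouched.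

Step 4
Reactants: 6 2-allyl-4-[(1S,2S)-1-hydroxy-1-(3,4,5-trimethoxyphenyl)propan-2-yl]phenol
Product: 9 (2S,3S)-3-methyl-5-(prop-2-en-1-yl)-2-(3,4,5-trimethoxyphenyl)-2,3-dihydro-1-benzofuran-6-ol, via para-quinol 7 (not isolated), via bicyclic hydroxy enone 8 (not isolated)
Conditions: PhI(OAc)2 (1.05 equiv), MeCN/H2O (3:1), 0 °C; aq. NaHCO3 wash, solvent switch; then TsOH·H2O (10 mol %), CH2Cl2, 25–40 °C
Reagents that add atoms: none
Why: PhI(OAc)2 oxidises the phenol by two electrons and water is captured at C3a to give para-quinol 7, in which C7a, meta to the phenol oxygen and unreactive in the arene, has become the β-carbon of the C7=C7a enone. Acid then drives intramolecular oxa-Michael addition of the C2 hydroxyl to C7a (5-exo-trig closure of the furan ring, cis-fused enone 8) and, through the dienol, ionisation of the tertiary allylic C3a hydroxyl with loss of the C7a proton, which rearomatises ring A and erases the transient C3a and C7a stereocentres. The closest known reaction types are the para-quinol oxa-Michael bicyclisation of 4-(2-hydroxyethyl)phenols to rengyolone-type enones and the acid-induced dehydrative aromatisation of para-quinol Michael adducts to meta-substituted phenols. No stereocentre of the product is created: C2 and C3 are carried over unchanged from 6, and the trans ring is also the thermodynamically preferred one should the C2–O bond ionise reversibly. The step needs regioselection between the enone β-carbons C7a and C4, which the C5 allyl group secures, because the C4=C5 enone is α-substituted and therefore much less electrophilic and more hindered, and closure at C7a keeps the more substituted enone. It also needs oxidation of the phenol alone beside the alkene and the trimethoxyarene, which the far lower oxidation potential of the phenol and water in large excess as the capturing nucleophile provide.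

**Compound list**

1 | 3,4,5-trimethoxybenzonitrile | N#Cc1cc(OC)c(OC)c(OC)c1 | starting material
2 | bromomagnesium ketiminate, bromo{[1-(3,4,5-trimethoxyphenyl)propylidene]amino}magnesium | CCC(=N[Mg]Br)c1cc(OC)c(OC)c(OC)c1 | intermediate (not isolated)
3 | 1-(3,4,5-trimethoxyphenyl)propan-1-one | CCC(=O)c1cc(OC)c(OC)c(OC)c1 | intermediate
4 | 2-allyl-4-bromophenol | C=CCc1cc(Br)ccc1O | starting material
5 | rac-2-(3-allyl-4-hydroxyphenyl)-1-(3,4,5-trimethoxyphenyl)propan-1-one | C=CCc1cc(ccc1O)C(C)C(=O)c1cc(OC)c(OC)c(OC)c1 | intermediate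
6 | 2-allyl-4-[(1S,2S)-1-hydroxy-1-(3,4,5-trimethoxyphenyl)propan-2-yl]phenol | C=CCc1cc(ccc1O)[C@@H]([C@H](O)c1cc(OC)c(OC)c(OC)c1)C | intermediate
7 | para-quinol, 2-allyl-4-hydroxy-4-[(1S,2R)-1-hydroxy-1-(3,4,5-trimethoxyphenyl)propan-2-yl]cyclohexa-2,5-dien-1-one, both C3a epimers; same spatial arrangement in the side chain as 6, the descriptor R arises only because the neighbouring ring carbon now bears oxygen | C=CCC1=CC(O)(C=CC1=O)[C@@H]([C@H](O)c1cc(OC)c(OC)c(OC)c1)C | intermediate (not isolated)
8 | bicyclic hydroxy enone, (2S,3R)-5-allyl-3a-hydroxy-3-methyl-2-(3,4,5-trimethoxyphenyl)-3,3a,7,7a-tetrahydro-1-benzofuran-6(2H)-one, cis-fused, both C3a/C7a pairs; C2 and C3 arranged as in 6 | C=CCC1=CC2(O)C(CC1=O)O[C@H](c3cc(OC)c(OC)c(OC)c3)[C@H]2C | intermediate (not isolated)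
9 | (2S,3S)-3-methyl-5-(prop-2-en-1-yl)-2-(3,4,5-trimethoxyphenyl)-2,3-dihydro-1-benzofuran-6-ol, trans | C=CCc1cc2c(cc1O)O[C@H](c1cc(OC)c(OC)c(OC)c1)[C@H]2C | target

Total step count: 4. Longest linear sequence: 4 (steps 1 to 4; compound 4 is bought).

**Steps most likely to fail**

Step 4 (key step). The conjugate addition may lose regiocontrol, with the C2 hydroxyl closing onto C4 instead of C7a and ending in the 7-allyl isomer. The oxidised phenol may also lose the benzylic C3 proton towards a para-quinone methide, or the oxidant may engage the allyl-bearing ring unselectively.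

The fallback introduces the allyl group last and sets out from 3. Ketone 3 is arylated with commercial 4-bromophenol under the conditions of step 2 to rac-2-(4-hydroxyphenyl)-1-(3,4,5-trimethoxyphenyl)propan-1-one F1. Hydrogenation as in step 3 should give 4-[(1S,2S)-1-hydroxy-1-(3,4,5-trimethoxyphenyl)propan-2-yl]phenol F2. PhI(OAc)2 in aqueous MeCN, then TsOH, should take F2 through the symmetrical para-quinol 4-hydroxy-4-[(1S,2R)-1-hydroxy-1-(3,4,5-trimethoxyphenyl)propan-2-yl]cyclohexa-2,5-dien-1-one F3 and the cis-fused (2S,3R)-3a-hydroxy-3-methyl-2-(3,4,5-trimethoxyphenyl)-3,3a,7,7a-tetrahydro-1-benzofuran-6(2H)-one F4 to (2S,3S)-3-methyl-2-(3,4,5-trimethoxyphenyl)-2,3-dihydro-1-benzofuran-6-ol F5. In F3 both enone β-carbons lead to the same arene, so no regiochemical question arises. Allyl bromide with K2CO3 in acetone should then give (2S,3S)-3-methyl-6-(prop-2-en-1-yloxy)-2-(3,4,5-trimethoxyphenyl)-2,3-dihydro-1-benzofuran F6. Aromatic Claisen rearrangement (PhNEt2, 190 °C) should move the allyl group mainly to C5, which is para to O1 and remote from the ring fusion, and so comes back to the route at 9.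

Step 3. Epimerisation of the α-stereocentre may lag behind reduction, so that kinetic instead of dynamic resolution operates. Discrimination between the matched and mismatched ketone may also be weak; either way diastereomer mixtures would result.

The fallback sets out from 5 and uses substrate control. LiBH(sBu)3 (2.2 equiv, THF, −78 °C) should reduce racemic 5 in the Felkin–Anh sense, hydride anti to the α-aryl group, to the racemic like-configured alcohol. This is 6 together with its enantiomer 2-allyl-4-[(1R,2R)-1-hydroxy-1-(3,4,5-trimethoxyphenyl)propan-2-yl]phenol F7. Preparative chromatography on a chiral stationary phase removes F7 and comes back to the route at 6.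

Step 2. Alkoxide or a palladium hydride may move the allyl double bond into conjugation, the terminal alkene may be consumed in a Heck-type reaction, and oxidative addition to the electron-rich bromophenoxide may be slow.

The fallback sets out from 4 and masks the phenol so that a weak base suffices. TIPSCl with imidazole in DMF should give (2-allyl-4-bromophenoxy)tri(propan-2-yl)silane F8. Arylation of 3 with F8 can then be run with K3PO4 (Pd2(dba)3, Xantphos, toluene, 80 °C), which cannot deprotonate the allylic position, to give rac-2-{3-allyl-4-[tri(propan-2-yl)silyloxy]phenyl}-1-(3,4,5-trimethoxyphenyl)propan-1-one F9. Bu4NF (THF, 0 °C) removes the silyl group and comes back to the route at 5.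

**Further compounds**

F1 | step 4 | rac-2-(4-hydroxyphenyl)-1-(3,4,5-trimethoxyphenyl)propan-1-one | CC(c1ccc(O)cc1)C(=O)c1cc(OC)c(OC)c(OC)c1
F2 | step 4 | 4-[(1S,2S)-1-hydroxy-1-(3,4,5-trimethoxyphenyl)propan-2-yl]phenol | Oc1ccc(cc1)[C@@H]([C@H](O)c1cc(OC)c(OC)c(OC)c1)C
F3 | step 4 | 4-hydroxy-4-[(1S,2R)-1-hydroxy-1-(3,4,5-trimethoxyphenyl)propan-2-yl]cyclohexa-2,5-dien-1-one | O=C1C=CC(O)(C=C1)[C@@H]([C@H](O)c1cc(OC)c(OC)c(OC)c1)C
F4 | step 4 | (2S,3R)-3a-hydroxy-3-methyl-2-(3,4,5-trimethoxyphenyl)-3,3a,7,7a-tetrahydro-1-benzofuran-6(2H)-one, cis-fused | O=C1C=CC2(O)C(C1)O[C@H](c3cc(OC)c(OC)c(OC)c3)[C@H]2C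
F5 | step 4 | (2S,3S)-3-methyl-2-(3,4,5-trimethoxyphenyl)-2,3-dihydro-1-benzofuran-6-ol | Oc1ccc2c(c1)O[C@H](c1cc(OC)c(OC)c(OC)c1)[C@H]2C
F6 | step 4 | (2S,3S)-3-methyl-6-(prop-2-en-1-yloxy)-2-(3,4,5-trimethoxyphenyl)-2,3-dihydro-1-benzofuran | C=CCOc1ccc2c(c1)O[C@H](c1cc(OC)c(OC)c(OC)c1)[C@H]2C
F7 | step 3 | 2-allyl-4-[(1R,2R)-1-hydroxy-1-(3,4,5-trimethoxyphenyl)propan-2-yl]phenol | C=CCc1cc(ccc1O)[C@H]([C@@H](O)c1cc(OC)c(OC)c(OC)c1)C
F8 | step 2 | (2-allyl-4-bromophenoxy)tri(propan-2-yl)silane | C=CCc1cc(Br)ccc1O[Si](C(C)C)(C(C)C)C(C)C
F9 | step 2 | rac-2-{3-allyl-4-[tri(propan-2-yl)silyloxy]phenyl}-1-(3,4,5-trimethoxyphenyl)propan-1-one | C=CCc1cc(ccc1O[Si](C(C)C)(C(C)C)C(C)C)C(C)C(=O)c1cc(OC)c(OC)c(OC)c1
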